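Ring positions are numbered as in the isoflavone: O1 to C8a for rings A and C, C1' to C6' for ring B. In the chromene names of the intermediates, C6 = C1', C7 = C2', C8 = C3', C8a = C4', C4a = C5' and C5 = C6'.

## Analysis of the target

Target 24 is an isoflavone: a 5,7-dihydroxy-4H-chromen-4-one (benzo ring A fused to the 4-pyranone ring C) that carries a pentasubstituted benzene ring B at C3. Ring B is fused along C4'–C5' to a 2,2-dimethyl-2H-pyran (ring D, oxygen on C4', cis styrenic alkene on C5'), has a free hydroxyl at C3' and a 3-methylbut-2-enyl (prenyl) group at C2', right beside the bond to C3; only C6' bears hydrogen. There is no stereocenter and no alkene whose geometry has to be set, so the problem is one of regiochemistry and functional-group tolerance. The sensitive groups are the prenyl group next to a free phenol (acid closes it to a chroman), the chromene alkene (acid, electrophiles, hydrogenation), the 4-pyranone (opened by hydroxide at C2) and the electron-rich phloroglucinol-type ring A. The difficulty lies in the contiguous substitution C1'–C5' of ring B: the catechol oxygens O3' and O4' must be told apart and the prenyl group placed at the most crowded carbon, while ring C must be built under conditions that ring D survives. The strategy rests on the C2=C3 double bond of ring C. It is a trisubstituted alkene between O1 and the C4 ketone, so it can be read as the union of two terminal alkenes: a vinyl ether on O1 and the methylene of a 2-arylprop-2-en-1-one on C4.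

## Retrosynthetic reasoning

24 ⇒ 23. The two aryl–O–CH2OMe bonds on ring A are cut last. The ring A phenols must stay masked throughout, because the 7-OH is the most acidic oxygen and would compete in the O1 vinylation and the O3' allylation. Acetal ethers withstand the organometallic, fluoride, palladium and thermal steps and leave under dilute acid. The forward step must remove them without letting the prenyl group add to the neighbouring O3'–H.

23 ⇒ 21 ⇒ 20. The C2'–CH2 bond of the prenyl group is cut by a retro-Claisen step to the O3' 1,1-dimethylallyl ether 21 (dienone 22 lies between), and the O3'–C bond of 21 is cut to phenol 20. C2' is not where an electrophile would go, since ring A is far more nucleophilic. A sigmatropic shift from O3' has no choice: of its two ortho positions C4' carries the pyran oxygen, so only C2' can rearomatise. The prenyl group is introduced after the key step on purpose, because a prenyl group or terminal allyl ether on ring B would offer the metathesis catalyst a second, five-membered closure with the enone methylene.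

20 ⇒ 19. The O3'–Si bond is cut. O3' needs a group that survives every step up to the key step and is removed without touching the acetals; a bulky aryl silyl ether cleaved by a fluoride source does this.

19 ⇒ 18. This is the key disconnection. The C2=C3 bond of ring C is cut as a retro-metathesis, giving the aryl vinyl ether on O1 and the 2-arylprop-2-en-1-one on C4 in 18. Cutting here, rather than at O1–C2 or C3–C4, means ring C is closed by forming only a C=C bond under neutral conditions; every other bond of ring C is already present. The forward reaction must pick the two terminal alkenes out of four C=C bonds and close the six-membered ring, with the chromene alkene as a spectator.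

18 ⇒ 16 ⇒ 15. The exocyclic methylene on C3 is removed (Mannich base 17 lies between), giving the deoxybenzoin vinyl ether 16. This carbon is only a handle and leaves again in the key step. The O1–vinyl bond is then cut to the 2-hydroxydeoxybenzoin 15. In the forward direction O1 must be vinylated first, because a free ortho phenol would add to the α-methylene ketone (oxa-Michael) and give an isoflavanone.

15 ⇒ 14 ⇒ 13 ⇒ 10 + 8. One acetal of tris-ether 14 is cut to free O1, the ketone is taken back to carbinol 13, and the bond between the carbinol carbon (future C4) and ring A (future C4a) is cut. This gives the aryl nucleophile 11/12, made from the symmetric tris-ether 10, and arylacetaldehyde 8. A Friedel–Crafts acylation of triol 9 with an arylacetic acid would make the same bond in one step but needs a strong Lewis acid with heating, which the chromene and the silyl ether would not survive and which cannot be run on an acetal-protected ring A. The organometallic route is regiochemically automatic, since all three ring CH positions of 10 are equivalent. The one differentiation needed, one acetal out of three, is supplied by the new ketone, which activates its ortho neighbours.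

8 ⇒ 7 ⇒ 6. The aldehyde carbon of 8 (future C4) is removed through enol ether 7 (Wittig C=C bond) to the aromatic aldehyde 6. Ring B thus stays an aromatic aldehyde for as long as that group is needed to direct the first etherification.

6 ⇒ 4 ⇒ 3 ⇒ 1 + 2. Ring D is opened at the C5'–C and O4'–C bonds of the pyran through allenylphenol 5 to propargyl ether 4; the silyl group is removed to 3, and the O4'–C bond is cut to 1 and 2. The para-formyl group of 1 makes the 4-OH (future O4') clearly more acidic than the 3-OH (future O3'), so the two catechol oxygens are told apart in the first step without a protecting group. In 4 the rearrangement can only end at C5, because C3 carries oxygen.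

10 ⇒ 9. Three O–C bonds are cut; 10 comes from exhaustive acetal formation on commercial 9.

## Alternatives that were turned down

Alternative 1: Ring B itself is disconnected across C1'–C2' and C5'–C6', back to the pyrano-fused 2-pyranone A2 and the alkynoate A3 (methyl propiolate). In the forward sense A3 adds as a dienophile across the pyranone diene and the bridged lactone aromatises by decarboxylation to ester A1, which already carries ring D, the protected O3' and the prenyl group.
- For: the whole substitution pattern of ring B comes from one step, and the donor oxygen on the pyranone (future O4') polarises the diene in the required sense (future C5' to the unsubstituted alkyne carbon). The prenyl group never has to be forced into C2' by a late rearrangement; on this point the alternative is stronger.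
- Against: A2 is a tetrasubstituted, doubly oxygenated pyranone that needs its own multi-step synthesis. Such cycloadditions need temperatures at which the 2H-pyran ring of A2 can open electrocyclically and the prenyl group can react as an ene partner. A1 is only a ring B fragment, so its ester must still be homologated and rings A and C built.
- Comparison: the chosen route reaches the ring B fragment 8 in five standard steps with regiochemistry fixed by the formyl group of 1. It places its risk in a ring C closure that has a classical rescue from 15.

Alternative 2: Ring A is disconnected across C5–C6 and C7–C8, back to the monocyclic 4-pyranone ester A5 and the acetyl donor A6 (N-methoxy-N-methylacetamide). In the forward sense the 2-methyl group of A5 (vinylogous to the ketone) is deprotonated and C-acetylated by A6; the new methyl ketone enolate then condenses on the neighbouring ester and the ring enolises to give A4 with both ring A hydroxyls free.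
- For: ring A needs no protecting group and no late deprotection. Here the alternative is stronger than the chosen route, which carries two acetals from step 6 to step 16.
- Against: the base must choose the methyl group of A5 over conjugate addition at the unsubstituted ring carbon (future C2), the ester and the ketone, and the second condensation needs a dianion on a base-sensitive pyranone. A5 must already carry the finished ring B, prenyl included, so the ring B problem is only moved forward and solved by the same Claisen chemistry. A4 still needs an acidic deprotection at O3' beside the prenyl group, the same hazard as step 16.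
- Comparison: the route is longer before its key step and that step has no simple rescue. The chosen key step runs on a neutral substrate under neutral conditions and every step before it is standard.

Alternative 3: Ring D and the prenyl group are disconnected together (the C5'–C and O4'–C bonds of the pyran and the C2'–CH2 bond), back to isoflavone A8 with a 1,1-dimethylpropargyl ether on O4' and a 1,1-dimethylallyl ether on O3'. On heating, the propargyl ether rearranges to C5' and closes the pyran while the allyl ether rearranges to C2', giving A7 (the same compound as 23).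
- For: each ether has exactly one ortho position that can rearomatise, so both regiochemistries are dictated, and two structural elements arise in one operation. On step economy of the end game this is clearly stronger than the chosen route, which spends steps 1–3 and 13–15 on the same two rearrangements.
- Against: two tertiary ethers must be placed on neighbouring oxygens of an isoflavone ring B, where nothing differentiates O3' from O4' the way the formyl group does in 1, and the second etherification takes place beside the first bulky group. The allyl shift needs less heat than the propargyl shift, so the prenylphenol formed first must survive the higher temperature with its free O3'–H beside the alkene. Crowding favours elimination of the allyl group over rearrangement. The strategy leaves ring C to be made by other means.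
- Comparison: the chosen route gives up this economy but runs each rearrangement on a substrate with one path and one thermally labile group. The O3'/O4' assignment is secure from step 1.

Key step: step 12

Remark on the chemistry: O3' is carried as a triisopropylsilyl ether, because an aryl tert-butyldimethylsilyl ether would be at risk in the two dilute-acid steps and towards the ylide and the organometallic reagent before the key step; the key step itself is unaffected.

## Route

Step 1
Reactants: 1 3,4-dihydroxybenzaldehyde; 2 3-chloro-3-methylbut-1-yne
Product: 3 3-hydroxy-4-[(2-methylbut-3-yn-2-yl)oxy]benzaldehyde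
Conditions: K2CO3 (1.1 equiv), KI, CuI (cat.), acetone, 55 °C
Reagents that add atoms: none
Why: Copper-assisted O-alkylation of a phenoxide by the tertiary propargylic chloride; one equivalent of carbonate ionises only the 4-OH, which is para to the formyl group and clearly more acidic than the 3-OH, so the ether should form at O4 (future pyran oxygen O4').

Step 2
Reactants: 3 3-hydroxy-4-[(2-methylbut-3-yn-2-yl)oxy]benzaldehyde
Product: 4 4-[(2-methylbut-3-yn-2-yl)oxy]-3-[(triisopropylsilyl)oxy]benzaldehyde
Conditions: i-Pr3SiCl, imidazole, DMF, rt
Reagents that add atoms: chlorotriisopropylsilane, CC(C)[Si](Cl)(C(C)C)C(C)C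
Why: Imidazole-promoted silylation of the remaining phenol; the aryl triisopropylsilyl ether should withstand the ylide, the organometallic reagent, dilute acid and heat of the following steps and still fall to fluoride.

Step 3
Reactants: 4 4-[(2-methylbut-3-yn-2-yl)oxy]-3-[(triisopropylsilyl)oxy]benzaldehyde
Product: 6 2,2-dimethyl-8-[(triisopropylsilyl)oxy]-2H-chromene-6-carbaldehyde, via ortho-allenylphenol 5 (not isolated)
Conditions: PhNEt2, 190 °C
Reagents that add atoms: none
Why: Aromatic propargyl Claisen rearrangement ([3,3]) to C5, the only ortho position that can rearomatise because C3 carries the silyloxy group, gives 5; a [1,5]-hydrogen shift and oxa-6π-electrocyclisation then close the 2,2-dimethyl-2H-pyran ring.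

Step 4
Reactants: 6 2,2-dimethyl-8-[(triisopropylsilyl)oxy]-2H-chromene-6-carbaldehyde
Product: 7 6-(2-methoxyethenyl)-2,2-dimethyl-8-[(triisopropylsilyl)oxy]-2H-chromene (E/Z mixture)
Conditions: Ph3P(CH2OMe)Cl, NaN(SiMe3)2, THF, 0 °C → rt
Reagents that add atoms: (methoxymethyl)triphenylphosphonium chloride, COC[P+](c1ccccc1)(c1ccccc1)c1ccccc1.[Cl-]
Why: Wittig reaction with the non-stabilised methoxymethylene ylide adds the carbon that becomes C4; the alkene geometry is irrelevant because both isomers converge in step 5.

Step 5
Reactants: 7 6-(2-methoxyethenyl)-2,2-dimethyl-8-[(triisopropylsilyl)oxy]-2H-chromene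
Product: 8 2-{2,2-dimethyl-8-[(triisopropylsilyl)oxy]-2H-chromen-6-yl}acetaldehyde
Conditions: 2 M aq. HCl, THF, 45 °C
Reagents that add atoms: water, O
Why: Acid-catalysed enol ether hydrolysis (C-protonation to the oxocarbenium ion, hydration, loss of methanol); the aryl triisopropylsilyl ether and the 2,2-dimethylchromene should tolerate dilute aqueous acid, and 8 is used at once because arylacetaldehydes self-condense.

Step 6
Reactants: 9 phloroglucinol
Product: 10 1,3,5-tris(methoxymethoxy)benzene
Conditions: NaH, MOMCl, DMF, 0 °C → rt
Reagents that add atoms: chloromethyl methyl ether, COCCl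
Why: Williamson-type O-alkylation of the triphenoxide; the hard, oxocarbenium-like electrophile should react at oxygen rather than at ring carbon.

Step 7
Reactants: 10 1,3,5-tris(methoxymethoxy)benzene; 8 2-{2,2-dimethyl-8-[(triisopropylsilyl)oxy]-2H-chromen-6-yl}acetaldehyde
Product: 13 (±)-2-{2,2-dimethyl-8-[(triisopropylsilyl)oxy]-2H-chromen-6-yl}-1-[2,4,6-tris(methoxymethoxy)phenyl]ethan-1-ol, via 2,4,6-tris(methoxymethoxy)phenyllithium 11 (not isolated), via aryldichlorocerium 12 (not isolated)
Conditions: n-BuLi, THF, 0 °C; CeCl3, −78 °C; then 8, −78 °C; aq. NH4Cl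
Reagents that add atoms: none
Why: Directed ortho-lithiation between two acetal oxygens gives 11; transmetalation to the less basic organocerium 12 should suppress enolisation of the arylacetaldehyde in favour of 1,2-addition. The carbinol carbon is formed racemic and is oxidised in step 8.

Step 8
Reactants: 13 (±)-2-{2,2-dimethyl-8-[(triisopropylsilyl)oxy]-2H-chromen-6-yl}-1-[2,4,6-tris(methoxymethoxy)phenyl]ethan-1-ol
Product: 14 2-{2,2-dimethyl-8-[(triisopropylsilyl)oxy]-2H-chromen-6-yl}-1-[2,4,6-tris(methoxymethoxy)phenyl]ethan-1-one
Conditions: Dess–Martin periodinane, CH2Cl2, 0 °C → rt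
Reagents that add atoms: none
Why: Dess–Martin oxidation of the secondary benzylic alcohol under neutral, non-aqueous conditions that should leave the acetals, the silyl ether and the chromene alkene untouched; the stereocenter of 13 disappears.

Step 9
Reactants: 14 2-{2,2-dimethyl-8-[(triisopropylsilyl)oxy]-2H-chromen-6-yl}-1-[2,4,6-tris(methoxymethoxy)phenyl]ethan-1-one
Product: 15 2-{2,2-dimethyl-8-[(triisopropylsilyl)oxy]-2H-chromen-6-yl}-1-[2-hydroxy-4,6-bis(methoxymethoxy)phenyl]ethan-1-one
Conditions: conc. aq. HCl (cat.), MeOH–THF, 0 °C → rt, stopped at mono-cleavage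
Reagents that add atoms: none
Why: Acid-catalysed acetal exchange with methanol should be fastest for an acetal ortho to the ketone, because the carbonyl oxygen hydrogen-bonds to the departing phenol oxygen and strain of the 2,6-disubstituted aryl ketone is relieved. Once one ortho phenol is free it chelates the carbonyl, so the second ortho acetal and the para acetal lose this assistance; the silyl ether is stable to dilute acid.

Step 10
Reactants: 15 2-{2,2-dimethyl-8-[(triisopropylsilyl)oxy]-2H-chromen-6-yl}-1-[2-hydroxy-4,6-bis(methoxymethoxy)phenyl]ethan-1-one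
Product: 16 1-[2-(ethenyloxy)-4,6-bis(methoxymethoxy)phenyl]-2-{2,2-dimethyl-8-[(triisopropylsilyl)oxy]-2H-chromen-6-yl}ethan-1-one
Conditions: Cu(OAc)2 (2 equiv), 2,4,6-trivinylcyclotriboroxane–pyridine complex, pyridine, 4 Å MS, CH2Cl2, rt, N2
Reagents that add atoms: 2,4,6-trivinylcyclotriboroxane–pyridine complex, C=CB1OB(C=C)OB(C=C)O1.c1ccncc1
Why: Chan–Lam-type oxidative O-vinylation: a vinyl group passes from boron to divalent copper, the phenoxide binds, a second equivalent of the copper salt oxidises the complex to trivalent copper, and C–O reductive elimination gives the aryl vinyl ether. Using the copper salt itself as oxidant under nitrogen avoids aerobic oxidation of the doubly activated ketone CH2.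

Step 11
Reactants: 16 1-[2-(ethenyloxy)-4,6-bis(methoxymethoxy)phenyl]-2-{2,2-dimethyl-8-[(triisopropylsilyl)oxy]-2H-chromen-6-yl}ethan-1-one
Product: 18 1-[2-(ethenyloxy)-4,6-bis(methoxymethoxy)phenyl]-2-{2,2-dimethyl-8-[(triisopropylsilyl)oxy]-2H-chromen-6-yl}prop-2-en-1-one, via Mannich base 17 (not isolated)
Conditions: CH2(NMe2)2, Ac2O, THF, 0 → 45 °C
Reagents that add atoms: bis(dimethylamino)methane, CN(C)CN(C)C
Why: Mannich reaction of the benzylic ketone CH2 with the iminium ion formed from the aminal and Ac2O gives 17, whose dimethylamino group is eliminated through its N-acetylammonium ion (α-methylenation of a deoxybenzoin). O1 is already capped as the vinyl ether, so no oxa-Michael closure to an isoflavanone can follow; 18 is used directly because 2-aryl enones dimerise on standing.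

Step 12
Reactants: 18 1-[2-(ethenyloxy)-4,6-bis(methoxymethoxy)phenyl]-2-{2,2-dimethyl-8-[(triisopropylsilyl)oxy]-2H-chromen-6-yl}prop-2-en-1-one
Product: 19 3-{2,2-dimethyl-8-[(triisopropylsilyl)oxy]-2H-chromen-6-yl}-5,7-bis(methoxymethoxy)-4H-chromen-4-one
Conditions: RuCl2(H2IMes)(=CH-C6H4-2-O-i-Pr) (second-generation Hoveyda–Grubbs catalyst, H2IMes = 1,3-dimesitylimidazolidin-2-ylidene, 10 mol%), toluene, 0.005 M, 80 °C, argon sparge
Reagents that add atoms: none
Why: Proposed new method: the ruthenium benzylidene should exchange first with the unhindered aryl vinyl ether to give the aryloxycarbene Ru=CH–OAr, which adds intramolecularly ([2+2]) across the 1,1-disubstituted enone methylene with ruthenium on the CH2 carbon; cycloreversion of the ruthenacyclobutane releases the O1–C2H=C3(aryl)–C4(=O) unit and Ru=CH2, and the two terminal CH2 groups leave as ethylene. The closest known reaction type is ring-closing metathesis of aryl vinyl ethers with a second ortho-tethered alkene to give benzofurans and chromenes; closure onto a 2-aryl enone to give a 4-pyranone is the untested extension. Ring C is closed as a six-membered ring with both alkene carbons inside the ring, the reacting ends being held cis on ring A through O1 and the C4 carbonyl. No stereocenter is formed. The step needs chemoselectivity among four C=C bonds: ring B carries no terminal alkene at this stage (no prenyl group, no allyl ether), the chromene C3=C4 bond is an unstrained cis ring alkene shielded by the gem-dimethyl group, and the electron-poor, hindered enone methylene should not dimerise, so only the six-membered closure is open. The product is a trisubstituted push–pull alkene (vinylogous ester) that should not re-enter the cycle; high dilution and the argon sweep counter vinyl ether dimerisation and the slow turnover expected of a heteroatom-stabilised carbene.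

Step 13
Reactants: 19 3-{2,2-dimethyl-8-[(triisopropylsilyl)oxy]-2H-chromen-6-yl}-5,7-bis(methoxymethoxy)-4H-chromen-4-one
Product: 20 3-(8-hydroxy-2,2-dimethyl-2H-chromen-6-yl)-5,7-bis(methoxymethoxy)-4H-chromen-4-one
Conditions: n-Bu4NF, AcOH, THF, 0 °C
Reagents that add atoms: none
Why: Fluoride cleavage of the aryl silyl ether, driven by Si–F bond formation; acetic acid buffers the phenoxide so that the pyranone ring is not opened, and the acetals are inert to fluoride.

Step 14
Reactants: 20 3-(8-hydroxy-2,2-dimethyl-2H-chromen-6-yl)-5,7-bis(methoxymethoxy)-4H-chromen-4-one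
Product: 21 3-{2,2-dimethyl-8-[(2-methylbut-3-en-2-yl)oxy]-2H-chromen-6-yl}-5,7-bis(methoxymethoxy)-4H-chromen-4-one
Conditions: Pd(PPh3)4 (5 mol%), tert-butyl 2-methylbut-3-en-2-yl carbonate, 4 Å MS, THF, 0 °C
Reagents that add atoms: tert-butyl 2-methylbut-3-en-2-yl carbonate, C=CC(C)(C)OC(=O)OC(C)(C)C
Why: Tsuji–Trost O-allylation: zerovalent palladium ionises the tertiary allylic carbonate to a 1,1-dimethyl-π-allyl complex, and the tert-butoxide released on decarboxylation deprotonates the phenol. At low temperature the phenoxide should attack the more substituted terminus under kinetic control, giving the tertiary ether.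

Step 15
Reactants: 21 3-{2,2-dimethyl-8-[(2-methylbut-3-en-2-yl)oxy]-2H-chromen-6-yl}-5,7-bis(methoxymethoxy)-4H-chromen-4-one
Product: 23 3-[8-hydroxy-2,2-dimethyl-7-(3-methylbut-2-en-1-yl)-2H-chromen-6-yl]-5,7-bis(methoxymethoxy)-4H-chromen-4-one, via ortho-dienone 22 (not isolated)
Conditions: PhNEt2, 130 °C
Reagents that add atoms: none
Why: Aromatic Claisen rearrangement ([3,3]) of the 1,1-dimethylallyl ether: of the two ortho positions of O3', C4' (chromene C8a) bears the pyran oxygen and cannot rearomatise, so the allyl unit should arrive with allylic inversion at C2' (chromene C7) as a prenyl group and dienone 22 tautomerises to the phenol. The weakly basic amine solvent suppresses acid-induced loss of the allyl group and cyclisation of the product.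

Step 16
Reactants: 23 3-[8-hydroxy-2,2-dimethyl-7-(3-methylbut-2-en-1-yl)-2H-chromen-6-yl]-5,7-bis(methoxymethoxy)-4H-chromen-4-one
Product: 24 5,7-dihydroxy-3-[8-hydroxy-2,2-dimethyl-7-(3-methylbut-2-en-1-yl)-2H-chromen-6-yl]-4H-chromen-4-one
Conditions: 3 M aq. HCl–MeOH, 45 °C
Reagents that add atoms: none
Why: Acid-catalysed acetal exchange with methanol removes both aryl methoxymethyl ethers; moderate temperature and monitoring are meant to keep the prenyl group from cyclising onto the neighbouring O3'–H and the chromene alkene from being hydrated.

## Compound list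

1 | 3,4-dihydroxybenzaldehyde | O=Cc1ccc(O)c(O)c1 | starting material
2 | 3-chloro-3-methylbut-1-yne | CC(C)(Cl)C#C | starting material
3 | 3-hydroxy-4-[(2-methylbut-3-yn-2-yl)oxy]benzaldehyde | O=Cc1ccc(OC(C)(C)C#C)c(O)c1 | intermediate
4 | 4-[(2-methylbut-3-yn-2-yl)oxy]-3-[(triisopropylsilyl)oxy]benzaldehyde | O=Cc1ccc(OC(C)(C)C#C)c(O[Si](C(C)C)(C(C)C)C(C)C)c1 | intermediate
5 | 4-hydroxy-3-(3-methylbuta-1,2-dien-1-yl)-5-[(triisopropylsilyl)oxy]benzaldehyde | O=Cc1cc(C=C=C(C)C)c(O)c(O[Si](C(C)C)(C(C)C)C(C)C)c1 | intermediate (not isolated)
6 | 2,2-dimethyl-8-[(triisopropylsilyl)oxy]-2H-chromene-6-carbaldehyde | CC1(C)C=Cc2cc(C=O)cc(O[Si](C(C)C)(C(C)C)C(C)C)c2O1 | intermediate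
7 | 6-(2-methoxyethenyl)-2,2-dimethyl-8-[(triisopropylsilyl)oxy]-2H-chromene (E/Z mixture) | CC1(C)C=Cc2cc(C=COC)cc(O[Si](C(C)C)(C(C)C)C(C)C)c2O1 | intermediate
8 | 2-{2,2-dimethyl-8-[(triisopropylsilyl)oxy]-2H-chromen-6-yl}acetaldehyde | CC1(C)C=Cc2cc(CC=O)cc(O[Si](C(C)C)(C(C)C)C(C)C)c2O1 | intermediate
9 | phloroglucinol (benzene-1,3,5-triol) | Oc1cc(O)cc(O)c1 | starting material
10 | 1,3,5-tris(methoxymethoxy)benzene | COCOc1cc(OCOC)cc(OCOC)c1 | intermediate
11 | 2,4,6-tris(methoxymethoxy)phenyllithium | [Li]c1c(OCOC)cc(OCOC)cc1OCOC | intermediate (not isolated)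
12 | dichloro[2,4,6-tris(methoxymethoxy)phenyl]cerium | Cl[Ce](Cl)c1c(OCOC)cc(OCOC)cc1OCOC | intermediate (not isolated)
13 | (±)-2-{2,2-dimethyl-8-[(triisopropylsilyl)oxy]-2H-chromen-6-yl}-1-[2,4,6-tris(methoxymethoxy)phenyl]ethan-1-ol (racemic) | CC1(C)C=Cc2cc(CC(O)c3c(OCOC)cc(OCOC)cc3OCOC)cc(O[Si](C(C)C)(C(C)C)C(C)C)c2O1 | intermediate
14 | 2-{2,2-dimethyl-8-[(triisopropylsilyl)oxy]-2H-chromen-6-yl}-1-[2,4,6-tris(methoxymethoxy)phenyl]ethan-1-one | CC1(C)C=Cc2cc(CC(=O)c3c(OCOC)cc(OCOC)cc3OCOC)cc(O[Si](C(C)C)(C(C)C)C(C)C)c2O1 | intermediate
15 | 2-{2,2-dimethyl-8-[(triisopropylsilyl)oxy]-2H-chromen-6-yl}-1-[2-hydroxy-4,6-bis(methoxymethoxy)phenyl]ethan-1-one | CC1(C)C=Cc2cc(CC(=O)c3c(O)cc(OCOC)cc3OCOC)cc(O[Si](C(C)C)(C(C)C)C(C)C)c2O1 | intermediate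
16 | 1-[2-(ethenyloxy)-4,6-bis(methoxymethoxy)phenyl]-2-{2,2-dimethyl-8-[(triisopropylsilyl)oxy]-2H-chromen-6-yl}ethan-1-one | CC1(C)C=Cc2cc(CC(=O)c3c(OC=C)cc(OCOC)cc3OCOC)cc(O[Si](C(C)C)(C(C)C)C(C)C)c2O1 | intermediate
17 | (±)-3-(dimethylamino)-1-[2-(ethenyloxy)-4,6-bis(methoxymethoxy)phenyl]-2-{2,2-dimethyl-8-[(triisopropylsilyl)oxy]-2H-chromen-6-yl}propan-1-one (racemic) | CC1(C)C=Cc2cc(C(CN(C)C)C(=O)c3c(OC=C)cc(OCOC)cc3OCOC)cc(O[Si](C(C)C)(C(C)C)C(C)C)c2O1 | intermediate (not isolated)
18 | 1-[2-(ethenyloxy)-4,6-bis(methoxymethoxy)phenyl]-2-{2,2-dimethyl-8-[(triisopropylsilyl)oxy]-2H-chromen-6-yl}prop-2-en-1-one | CC1(C)C=Cc2cc(C(=C)C(=O)c3c(OC=C)cc(OCOC)cc3OCOC)cc(O[Si](C(C)C)(C(C)C)C(C)C)c2O1 | intermediate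
19 | 3-{2,2-dimethyl-8-[(triisopropylsilyl)oxy]-2H-chromen-6-yl}-5,7-bis(methoxymethoxy)-4H-chromen-4-one | CC1(C)C=Cc2cc(-c3coc4cc(OCOC)cc(OCOC)c4c3=O)cc(O[Si](C(C)C)(C(C)C)C(C)C)c2O1 | intermediate
20 | 3-(8-hydroxy-2,2-dimethyl-2H-chromen-6-yl)-5,7-bis(methoxymethoxy)-4H-chromen-4-one | CC1(C)C=Cc2cc(-c3coc4cc(OCOC)cc(OCOC)c4c3=O)cc(O)c2O1 | intermediate
21 | 3-{2,2-dimethyl-8-[(2-methylbut-3-en-2-yl)oxy]-2H-chromen-6-yl}-5,7-bis(methoxymethoxy)-4H-chromen-4-one | CC1(C)C=Cc2cc(-c3coc4cc(OCOC)cc(OCOC)c4c3=O)cc(OC(C)(C)C=C)c2O1 | intermediate
22 | (±)-3-[2,2-dimethyl-7-(3-methylbut-2-en-1-yl)-8-oxo-7,8-dihydro-2H-chromen-6-yl]-5,7-bis(methoxymethoxy)-4H-chromen-4-one (racemic) | CC(C)=CCC1C(=O)C2=C(C=CC(C)(C)O2)C=C1c1coc2cc(OCOC)cc(OCOC)c2c1=O | intermediate (not isolated)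
23 | 3-[8-hydroxy-2,2-dimethyl-7-(3-methylbut-2-en-1-yl)-2H-chromen-6-yl]-5,7-bis(methoxymethoxy)-4H-chromen-4-one | CC(C)=CCc1c(-c2coc3cc(OCOC)cc(OCOC)c3c2=O)cc2c(c1O)OC(C)(C)C=C2 | intermediate
24 | 5,7-dihydroxy-3-[8-hydroxy-2,2-dimethyl-7-(3-methylbut-2-en-1-yl)-2H-chromen-6-yl]-4H-chromen-4-one | CC(C)=CCc1c(-c2coc3cc(O)cc(O)c3c2=O)cc2c(c1O)OC(C)(C)C=C2 | target

## Step count and least certain steps

Total: 16 steps. Longest linear sequence: 15 steps (steps 1–5 and 7–16, from 1); the ring A branch is step 6.

Step 12 (key step, proposed new method). The most likely failure is a stalled cycle: the ruthenium may rest as a heteroatom-stabilised carbene derived from the vinyl ether, and the electron-poor, 1,1-disubstituted enone alkene may be reluctant to enter the metallacycle. Intermolecular vinyl ether dimerisation and thermal oligomerisation of the enone would then take over. Fallback by known chemistry: the route is left at 15, before vinylation. Heating 15 with N,N-dimethylformamide dimethyl acetal in toluene at 90 °C should give the enaminone 3-(dimethylamino)-2-{2,2-dimethyl-8-[(triisopropylsilyl)oxy]-2H-chromen-6-yl}-1-[2-hydroxy-4,6-bis(methoxymethoxy)phenyl]prop-2-en-1-one F1. Its phenol adds to the enamine carbon and dimethylamine is lost, so the route is rejoined at 19. This closes ring C at O1–C2 instead of C2=C3 and needs neither the vinyl ether nor the methylene handle.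

Step 10. The phenol is hydrogen-bonded to the ketone and therefore a weak ligand for copper, so conversion may be poor. The doubly activated ketone CH2 may also be oxidised by the divalent copper salt. Fallback: iridium-catalysed transfer vinylation of 15 with vinyl acetate ([IrCl(cod)]2, cod = cycloocta-1,5-diene, Na2CO3, toluene, 100 °C). This is a non-oxidative addition–elimination on an iridium phenoxide instead of an oxidative coupling; it sets out from 15 and returns at 16 without a new intermediate.

Step 9. Cleavage may not stop cleanly: a second acetal (para or the other ortho one) may be lost before the first is consumed, since the discrimination is only kinetic. Fallback: all three acetals of 14 are removed (3 M HCl–MeOH, 45 °C; the silyl ether stays) to give 2-{2,2-dimethyl-8-[(triisopropylsilyl)oxy]-2H-chromen-6-yl}-1-(2,4,6-trihydroxyphenyl)ethan-1-one F2. Treating F2 with two equivalents of MOMCl and i-Pr2NEt in CH2Cl2 at 0 °C should protect only the two hydroxyls not chelated to the ketone, returning the route at 15. This replaces selective deprotection by selective protection, at the cost of one step.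

Step 15. C2' lies between the chromone and O3', so the [3,3] shift may be slow enough for ionisation of the tertiary allyl ether (loss of the allyl group, return of 20) or migration towards the para position C6' to compete. Fallback: direct ortho C-alkylation of the sodium phenoxide of 20 (NaH, toluene, prenyl bromide, rt), where the tight ion pair in a non-polar solvent directs the electrophile to the only free ortho carbon. It sets out from 20 and returns at 23 without a new intermediate, replacing the sigmatropic step by an ionic one.

Step 7. The arylacetaldehyde may be deprotonated at its benzylic CH2 instead of being attacked at carbon, leading to recovered 10 and aldol products of 8. Fallback: 8 is oxidised (NaClO2, NaH2PO4, 2-methylbut-2-ene, t-BuOH–water) to 2-{2,2-dimethyl-8-[(triisopropylsilyl)oxy]-2H-chromen-6-yl}acetic acid F3. F3 is coupled with N,O-dimethylhydroxylamine hydrochloride (EDC, i-Pr2NEt, CH2Cl2) to N-methoxy-N-methyl-2-{2,2-dimethyl-8-[(triisopropylsilyl)oxy]-2H-chromen-6-yl}acetamide F4. Acylation of aryllithium 11 by F4 (THF, −78 → 0 °C) gives ketone 14 directly, returning the route at 14; an enolised amide is simply recovered, where an enolised aldehyde is lost.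

## Further compounds

F1 | step 12 | 3-(dimethylamino)-2-{2,2-dimethyl-8-[(triisopropylsilyl)oxy]-2H-chromen-6-yl}-1-[2-hydroxy-4,6-bis(methoxymethoxy)phenyl]prop-2-en-1-one (alkene geometry not defined) | CC1(C)C=Cc2cc(C(=CN(C)C)C(=O)c3c(O)cc(OCOC)cc3OCOC)cc(O[Si](C(C)C)(C(C)C)C(C)C)c2O1
F0 | step 10 | none | none
F2 | step 9 | 2-{2,2-dimethyl-8-[(triisopropylsilyl)oxy]-2H-chromen-6-yl}-1-(2,4,6-trihydroxyphenyl)ethan-1-one | CC1(C)C=Cc2cc(CC(=O)c3c(O)cc(O)cc3O)cc(O[Si](C(C)C)(C(C)C)C(C)C)c2O1
F0 | step 15 | none | none
F3 | step 7 | 2-{2,2-dimethyl-8-[(triisopropylsilyl)oxy]-2H-chromen-6-yl}acetic acid | CC1(C)C=Cc2cc(CC(=O)O)cc(O[Si](C(C)C)(C(C)C)C(C)C)c2O1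
F4 | step 7 | N-methoxy-N-methyl-2-{2,2-dimethyl-8-[(triisopropylsilyl)oxy]-2H-chromen-6-yl}acetamide | CC1(C)C=Cc2cc(CC(=O)N(C)OC)cc(O[Si](C(C)C)(C(C)C)C(C)C)c2O1
A1 | alternative 1 | methyl 8-(methoxymethoxy)-2,2-dimethyl-7-(3-methylbut-2-en-1-yl)-2H-chromene-6-carboxylate | COC(=O)c1cc2C=CC(C)(C)Oc2c(OCOC)c1CC=C(C)C
A2 | alternative 1 | 8-(methoxymethoxy)-2,2-dimethyl-7-(3-methylbut-2-en-1-yl)-2H,5H-pyrano[3,2-c]pyran-5-one | O=c1oc(CC=C(C)C)c(OCOC)c2OC(C)(C)C=Cc12
A3 | alternative 1 | methyl propiolate | COC(=O)C#C
A4 | alternative 2 | 5,7-dihydroxy-3-[8-(methoxymethoxy)-2,2-dimethyl-7-(3-methylbut-2-en-1-yl)-2H-chromen-6-yl]-4H-chromen-4-one | CC(C)=CCc1c(-c2coc3cc(O)cc(O)c3c2=O)cc2c(c1OCOC)OC(C)(C)C=C2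
A5 | alternative 2 | methyl 5-[8-(methoxymethoxy)-2,2-dimethyl-7-(3-methylbut-2-en-1-yl)-2H-chromen-6-yl]-2-methyl-4-oxo-4H-pyran-3-carboxylate | COC(=O)c1c(C)occ(-c2cc3C=CC(C)(C)Oc3c(OCOC)c2CC=C(C)C)c1=O
A6 | alternative 2 | N-methoxy-N-methylacetamide | CON(C)C(C)=O
A7 | alternative 3 | 3-[8-hydroxy-2,2-dimethyl-7-(3-methylbut-2-en-1-yl)-2H-chromen-6-yl]-5,7-bis(methoxymethoxy)-4H-chromen-4-one | CC(C)=CCc1c(-c2coc3cc(OCOC)cc(OCOC)c3c2=O)cc2c(c1O)OC(C)(C)C=C2
A8 | alternative 3 | 5,7-bis(methoxymethoxy)-3-{3-[(2-methylbut-3-en-2-yl)oxy]-4-[(2-methylbut-3-yn-2-yl)oxy]phenyl}-4H-chromen-4-one | COCOc1cc(OCOC)c2c(c1)occ(-c1ccc(OC(C)(C)C#C)c(OC(C)(C)C=C)c1)c2=O
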